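The target is disconnected across the 1,2‑dioxane ring of the cis‑fused dioxane–γ‑lactone, at C4–C4a and at O2–C3. C3 and C4 are read as the two carbons of a 1,1‑disubstituted alkene, C4a as a ketone carbonyl, and the peroxide‑bearing C7a as its α‑carbon. In the last step a TiCl4‑chelated (R)‑α‑(tert‑butylperoxy) γ‑keto ester takes up 2‑methyl‑12‑phenyldodec‑1‑ene. Prins‑type C–C bond formation, capture of the tertiary cation by the peroxide with loss of tert‑butyl, and lactonisation should give both rings and the C3 and C4a stereocentres in one operation. The precursor is acyclic and comes from asymmetric peroxidation of (E)‑4‑oxopent‑2‑enal.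

Key step: step 7

Remark on the chemistry: locants of the target follow the furo[3,2‑c][1,2]dioxin‑6‑one numbering (O1, O2, C3, C4, C4a, O5, C6, C7, C7a). The target is the (3R,4aR,7aR) isomer, with the lactone cis‑fused and the C3 methyl group cis to the lactone oxygen.

Step 1
Reactants: 1 phenylmagnesium bromide; 2 10‑bromodec‑1‑ene
Product: 3 10‑phenyldec‑1‑ene
Conditions: FeCl3 (5 mol%), TMEDA, THF, 0 °C, slow addition of 1
Reagents that add atoms: none
Why: Iron‑catalysed Kumada‑type sp2–sp3 cross‑coupling of an aryl Grignard reagent with a primary alkyl bromide should give the arylalkane, the terminal alkene being inert and too remote for radical cyclisation.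

Step 2
Reactants: 3 10‑phenyldec‑1‑ene; 4 2‑bromopropene
Product: 6 2‑methyl‑12‑phenyldodec‑1‑ene, via alkylborane 5 (not isolated)
Conditions: 9‑BBN, THF, 0 °C to rt; then 4, Pd(dppf)Cl2 (3 mol%), 3 M aq NaOH, 60 °C
Reagents that add atoms: none
Why: Anti‑Markovnikov hydroboration with 9‑BBN followed by B‑alkyl Suzuki–Miyaura coupling with the vinyl bromide should attach the isopropenyl end group without alkene isomerisation.

Step 3
Reactants: 7 2‑methylfuran
Product: 9 (E)‑4‑oxopent‑2‑enal, via (Z)‑4‑oxopent‑2‑enal 8 (not isolated)
Conditions: NBS, NaHCO3, acetone/H2O (10:1), −15 °C; then pyridine, rt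
Reagents that add atoms: water, O
Why: Oxidative ring opening of the furan (bromination at C5, addition of water, collapse of the 2,5‑dihydrofuran to the cis‑enedicarbonyl, as in a Clauson‑Kaas‑type 2,5‑dioxygenation) followed by pyridine‑mediated Z‑to‑E isomerisation should give the E keto‑enal.

Step 4
Reactants: 9 (E)‑4‑oxopent‑2‑enal
Product: 10 (3R)‑3‑(tert‑butylperoxy)‑4‑oxopentanal
Conditions: t‑BuOOH (5.5 M in decane, 1.5 equiv), (R)‑2‑{bis[3,5‑bis(trifluoromethyl)phenyl](trimethylsilyloxy)methyl}pyrrolidine (10 mol%), PhCO2H (10 mol%), toluene, −20 °C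
Reagents that add atoms: tert‑butyl hydroperoxide, CC(C)(C)OO
Why: This is an amine‑catalysed enantioselective oxa‑Michael addition of a hydroperoxide to an enal (iminium activation): the aldehyde, not the ketone, condenses with the secondary amine, so the peroxide adds at C3; the diaryl(silyloxy)methyl group of the (R)‑catalyst shields one face of the E‑iminium ion so that attack on the open face should give the (R)‑peroxide, and the acid co‑catalyst protonates the peroxy‑enamine before it can close to an epoxide.

Step 5
Reactants: 10 (3R)‑3‑(tert‑butylperoxy)‑4‑oxopentanal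
Product: 11 (3R)‑3‑(tert‑butylperoxy)‑4‑oxopentanoic acid
Conditions: NaClO2, NaH2PO4, 2‑methyl‑2‑butene, t‑BuOH/H2O, 0 °C
Reagents that add atoms: sodium chlorite, [Na+].[O-]Cl=O
Why: Pinnick oxidation is selective for the aldehyde and should leave the dialkyl peroxide, the ketone and the C3 stereocentre untouched under the buffered, mildly acidic conditions.

Step 6
Reactants: 11 (3R)‑3‑(tert‑butylperoxy)‑4‑oxopentanoic acid
Product: 12 methyl (3R)‑3‑(tert‑butylperoxy)‑4‑oxopentanoate
Conditions: TMSCHN2, MeOH/toluene, 0 °C
Reagents that add atoms: (trimethylsilyl)diazomethane, C[Si](C)(C)C=[N+]=[N-]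
Why: O‑Methylation of the carboxylic acid with TMSCHN2 in methanol is base‑free, which avoids Kornblum–DeLaMare fragmentation of the α‑peroxy ketone and β‑elimination of the peroxide.

Step 7
Reactants: 12 methyl (3R)‑3‑(tert‑butylperoxy)‑4‑oxopentanoate; 6 2‑methyl‑12‑phenyldodec‑1‑ene
Product: 14 (3R,4aR,7aR)‑3,4a‑dimethyl‑3‑(10‑phenyldecyl)‑3,4,4a,7a‑tetrahydrofuro[3,2‑c][1,2]dioxin‑6(7H)‑one, via hydroxy ester 13 (not isolated)
Conditions: TiCl4 (1.2 equiv), 6 (1.5 equiv), CH2Cl2, −78 to −20 °C; then aq NaHCO3
Reagents that add atoms: none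
Why: Proposed new method: TiCl4 should chelate the ketone oxygen and the proximal peroxy oxygen of 12; the CH2 terminus of 6 then adds to the activated carbonyl carbon (Prins‑type, Markovnikov) to give a tertiary carbenium ion at the future C3, the distal peroxy oxygen captures it, and the tert‑butyl peroxonium ion sheds tert‑butyl as tert‑butyl chloride, an irreversible exit towards which the reversible chloride and ene‑type alkene side channels of the cation can drain by re‑ionisation. The closest known reaction types are the Lewis‑acid [3+2] annulation of peroxycarbenium ions with alkenes to 1,2‑dioxolanes (the same capture of a tertiary cation by a peroxide oxygen), the Hosomi–Sakurai and Prins additions to chelated α‑alkoxy ketones (2‑alkyl‑1‑alkenes come close to allyltrimethylsilane in π‑nucleophilicity), and the dealkylative cyclisation of tert‑butyl peroxides through peroxonium ions. The 1,2‑dioxane closes by six‑membered, chair‑like attack of oxygen on the cationic carbon with both former alkene carbons inside the ring, and the γ‑lactone then closes by 5‑exo‑trig attack of the Cl3Ti–alkoxide on the methyl ester, which only the cis isomer can do. C4a is set by chelation control: the five‑membered chelate holds the CH2CO2Me group of (R)‑C7a on one face, the alkene attacks the opposite face, and this places the new C–O bond cis to the acetate arm, giving (4aR). C3 is set in the chair transition state of the ring closure, which carries the Cl3Ti–O group axial and should prefer the long chain equatorial and the methyl group axial, that is (3R); this preference is expected to be modest, so the C3 epimer is removed by chromatography. The step needs peroxide capture to win over loss of a proton and the O–O bond to survive the Lewis acid, which the low temperature, the non‑reducing tetravalent titanium and the robust tert‑butyl peroxide are chosen to secure.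

Compound list
1 | phenylmagnesium bromide | Br[Mg]c1ccccc1 | starting material
2 | 10‑bromodec‑1‑ene | C=CCCCCCCCCBr | starting material
3 | 10‑phenyldec‑1‑ene | C=CCCCCCCCCc1ccccc1 | intermediate
4 | 2‑bromopropene | CC(Br)=C | starting material
5 | 9‑(10‑phenyldecyl)‑9‑borabicyclo[3.3.1]nonane (alkylborane, not isolated) | c1ccccc1CCCCCCCCCCB1C2CCCC1CCC2 | intermediate
6 | 2‑methyl‑12‑phenyldodec‑1‑ene | C=C(C)CCCCCCCCCCc1ccccc1 | intermediate
7 | 2‑methylfuran | Cc1ccco1 | starting material
8 | (Z)‑4‑oxopent‑2‑enal (not isolated) | CC(=O)/C=C\C=O | intermediate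
9 | (E)‑4‑oxopent‑2‑enal | CC(=O)/C=C/C=O | intermediate
10 | (3R)‑3‑(tert‑butylperoxy)‑4‑oxopentanal | O=CC[C@H](C(C)=O)OOC(C)(C)C | intermediate
11 | (3R)‑3‑(tert‑butylperoxy)‑4‑oxopentanoic acid | OC(=O)C[C@H](C(C)=O)OOC(C)(C)C | intermediate
12 | methyl (3R)‑3‑(tert‑butylperoxy)‑4‑oxopentanoate | COC(=O)C[C@H](C(C)=O)OOC(C)(C)C | intermediate
13 | methyl 2‑[(3R,4R,6R)‑4‑hydroxy‑4,6‑dimethyl‑6‑(10‑phenyldecyl)‑1,2‑dioxan‑3‑yl]acetate (hydroxy ester, formed as its Cl3Ti–alkoxide, not isolated) | C[C@@]1(CCCCCCCCCCc2ccccc2)C[C@@](C)(O)[C@@H](CC(=O)OC)OO1 | intermediate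
14 | (3R,4aR,7aR)‑3,4a‑dimethyl‑3‑(10‑phenyldecyl)‑3,4,4a,7a‑tetrahydrofuro[3,2‑c][1,2]dioxin‑6(7H)‑one | C[C@@]1(CCCCCCCCCCc2ccccc2)C[C@@]2(C)OC(=O)C[C@H]2OO1 | target

Total step count: 7. Longest linear sequence: 5 steps (7 → 9 → 10 → 11 → 12 → 14).

Steps most likely to fail

1. Step 7 (proposed new method).
What may go wrong: the tertiary cation may lose a proton (ene‑type products) or be trapped as chloride faster than the hindered peroxide oxygen captures it. The Lewis acid may induce heterolysis of the O–O bond with acyl migration. The liberated tert‑butyl cation may alkylate the phenyl ring. Facial selectivity at C3 may be low.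
Fallback, with known reaction types only, which splits the operation into C–C bond formation and a separate peroxide ring closure. It sets out from alkylborane 5 (made from 3 as in step 2) and keto ester 12 and comes back at 14. Suzuki–Miyaura coupling of 5 with (2‑bromoallyl)trimethylsilane under the conditions of step 2 should give trimethyl(2‑methylidene‑12‑phenyldodecyl)silane F1. Chelation‑controlled Hosomi–Sakurai addition of F1 to 12 (TiCl4, CH2Cl2, −78 °C) and lactonisation on warming should give (4R,5R)‑4‑(tert‑butylperoxy)‑5‑methyl‑5‑(2‑methylidene‑12‑phenyldodecyl)oxolan‑2‑one F2. Iodocyclisation of F2 with NIS in CH2Cl2 at 0 °C (Markovnikov attack of the tert‑butylperoxy oxygen on the iodonium ion with loss of tert‑butyl) should give (3R,4aR,7aR)‑3‑(iodomethyl)‑4a‑methyl‑3‑(10‑phenyldecyl)‑3,4,4a,7a‑tetrahydrofuro[3,2‑c][1,2]dioxin‑6(7H)‑one F3 together with its C3 epimer. Radical deiodination of F3 (Bu3SnH, Et3B/air, toluene, 0 °C) should then give 14.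

2. Step 4.
What may go wrong: the peroxy‑enamine may close to the epoxide with loss of tert‑butoxide. The amine may trigger Kornblum–DeLaMare fragmentation at the α‑peroxy ketone or retro‑Michael loss of the hydroperoxide. Face selectivity on this doubly activated alkene may be eroded by an uncatalysed background addition. The 1,4‑dicarbonyl product may cyclise under acid (Paal–Knorr) with loss of the peroxide.
Fallback by resolution in place of asymmetric catalysis. It sets out from 9 and comes back at 11. Addition of t‑BuOOH to 9 with pyrrolidine (10 mol%) and PhCO2H in toluene should give racemic 3‑(tert‑butylperoxy)‑4‑oxopentanal F4. Pinnick oxidation as in step 5 should give racemic 3‑(tert‑butylperoxy)‑4‑oxopentanoic acid F5. Crystallisation with one enantiomer of 1‑phenylethylamine (chosen so that its salt with the (R)‑acid is the less soluble one) should give the 1‑phenylethylammonium (3R)‑3‑(tert‑butylperoxy)‑4‑oxopentanoate salt F6. Acidification with cold 1 M HCl should release 11.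

3. Step 3.
What may go wrong: over‑bromination of the electron‑rich furan, incomplete Z‑to‑E isomerisation, and loss of the small, electrophilic keto‑enal by volatility or oligomerisation during isolation.
Fallback through a storable masked form. It sets out from 7 and comes back at 9. Clauson‑Kaas methoxylation of 7 (Br2, MeOH, Na2CO3, −40 °C) should give distillable 2,5‑dimethoxy‑2‑methyl‑2,5‑dihydrofuran F7. Hydrolysis of F7 (acidic ion‑exchange resin, acetone/H2O, rt) and then a little pyridine should release 9 directly as a solution for step 4.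

Further compounds
F1 | step 7 | trimethyl(2‑methylidene‑12‑phenyldodecyl)silane | C[Si](C)(C)CC(=C)CCCCCCCCCCc1ccccc1
F2 | step 7 | (4R,5R)‑4‑(tert‑butylperoxy)‑5‑methyl‑5‑(2‑methylidene‑12‑phenyldodecyl)oxolan‑2‑one | C=C(CCCCCCCCCCc1ccccc1)C[C@@]1(C)OC(=O)C[C@H]1OOC(C)(C)C
F3 | step 7 | (3R,4aR,7aR)‑3‑(iodomethyl)‑4a‑methyl‑3‑(10‑phenyldecyl)‑3,4,4a,7a‑tetrahydrofuro[3,2‑c][1,2]dioxin‑6(7H)‑one | IC[C@@]1(CCCCCCCCCCc2ccccc2)C[C@@]2(C)OC(=O)C[C@H]2OO1
F4 | step 4 | racemic 3‑(tert‑butylperoxy)‑4‑oxopentanal | O=CCC(C(C)=O)OOC(C)(C)C
F5 | step 4 | racemic 3‑(tert‑butylperoxy)‑4‑oxopentanoic acid | OC(=O)CC(C(C)=O)OOC(C)(C)C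
F6 | step 4 | 1‑phenylethylammonium (3R)‑3‑(tert‑butylperoxy)‑4‑oxopentanoate (the amine, a single enantiomer, is drawn without its configuration) | CC([NH3+])c1ccccc1.[O-]C(=O)C[C@H](C(C)=O)OOC(C)(C)C
F7 | step 3 | 2,5‑dimethoxy‑2‑methyl‑2,5‑dihydrofuran | COC1C=CC(C)(OC)O1
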